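All runs come from a simulation for an exercise, and the scatter is random.

The theta and eta runs held the same initiator, 0.50 mM, yet they did not fall alike. Between 8.00 min and 15.0 min I read a slope of ln c(free monomer) of 0.0887 /min in theta and 0.118 /min in eta, so eta fell faster.

| flask | free monomer | initiator | remark | time |
|---|---|---|---|---|
| theta | 0.025 M | 0.50 mM | run made earlier |  |
| eta | 0.038 M | 0.50 mM | run made earlier |  |
| delta | 0.050 M | 0.25 mM | run made earlier |  |
| flask | 0.050 M | 0.50 mM |  | 25 min |

| run | time / min | monomer in chains / % | free monomer / % |
|---|---|---|---|
| theta | 2.50 | 3.8 | 95.9 |
| theta | 5.00 | 14.4 | 83.1 |
| theta | 8.00 | 30.7 | 65.5 |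
| theta | 10.0 | 42.6 | 56.1 |
| theta | 12.0 | 51.9 | 44.9 |
| theta | 15.0 | 63.8 | 35.2 |
| eta | 2.50 | 6.9 | 91.5 |
| eta | 5.00 | 21.6 | 78.3 |
| eta | 8.00 | 39.8 | 58.1 |
| eta | 10.0 | 53.0 | 46.2 |
| eta | 12.0 | 65.0 | 36.5 |
| eta | 15.0 | 71.2 | 25.5 |
| delta | 3.00 | 6.8 | 94.4 |
| delta | 6.00 | 20.4 | 79.7 |
| delta | 10.0 | 40.7 | 60.2 |
| delta | 12.0 | 48.0 | 50.7 |
| delta | 15.0 | 59.7 | 40.1 |

(standard deviation of a reading: 1 percentage point)

1. whether the average number of monomer units in a chain (chains begun, living or dead) reaches 500 by 25 min (yes / no)
2. average number of monomer units in a chain (chains begun, living or dead) at 25 min

- the average divides the monomer in chains by the number of chains begun, living and dead together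
- the earlier runs were read with a standard deviation of 1 percentage point
- the earlier runs do not show the number of chains; that part of a forecast is a guess

My first estimate came from a balance of the initiator, which is charged in the smaller amount, the limiting reagent in the usual term. Each initiator either begins a chain or is lost. If each one began a chain, the flask would reach 100 units per chain with its free monomer entirely in chains, which is below 500.

But if chains keep growing, equal initiator should then give equal numbers of chains and equal slopes. The slopes I read in eta and theta gave a ratio of 1.33, so I took it that some initiator begins no chain, and I gave up the first estimate. I turned the question round. The allowed share is the largest part of the charged initiator that may begin chains if the average is to reach the wanted length, with the free monomer entirely in chains: c(free monomer) over 500 times c(initiator), or 20.0%. Multiplied by the part of the free monomer then in chains, it holds at any moment in the flask.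

My objection was that the readings show no chain count. So whether the flask stayed within that share remained a guess, though I thought it possible.

The forecast differed. It answered no, with an average of 130, and judged that the length “would need only about 20% of the initiator to start chains, which seems unlikely”.

The flask gave yes, with an average of 582 at 25 min.

    initiator + monomer in chains → spent initiator (k = 22.6 /M/min)
    free monomer + initiator → living end + monomer in chains (k = 0.745 /M/min)
    free monomer + living end → monomer in chains + living end, rate k3*[living end]*[free monomer] (k = 1580 /M/min)

The living end stood at 8.01 × 10⁻⁵ M at 25.0 min, which is 16.0% of the initiator charged. With 93.2% of the free monomer in chains at that time, the allowed share was 18.6%, more than that part. The length was reached at 15.8 min with 80.9% of the free monomer reacted. The same flask stopped at 12.5 min ended at an average of 438 with 70.1% of the free monomer in chains, and the allowed share, rescaled to that length, gives 16.0%.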